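**Plan**

- **Cuts (labdane numbering).** First the helpers come off: the C19 4‑methoxybenzyl ester, the C17 ethyl ester, and C13–SPh as a masked C13=C14. Then C9–C10 of ring B is cut, then C8=C9 (olefination), then C4–C18 (enolate methylation), then C4–C5 and C2–C3 of ring A (Diels–Alder).
- **Enabling feature.** The quaternary ring‑fusion carbon C10 carries a CH3 and stands β to C8, the ring B carbon that bears the C17 carboxyl. C9–C10 is therefore the bond of a conjugate addition of a tertiary C10 radical (H· added to C1 of a ring A C1=C10 alkene) to a C8=C9 enoate.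
- **Forward order.** The lactone ring is bought closed. Ring A is made by Diels–Alder reaction. The ring A phosphonate and the lactone aldehyde are joined at C8=C9. Ring B is closed last, 6‑endo, at C9–C10.
- **Stereochemistry.** C5 comes from a catalytic asymmetric Diels–Alder reaction and C4 from methylation anti to the C5 chain. C10 and C9 are set in the key step (chair–chair closure, Z‑enoate, β face screened by the axial C19 ester). C8 is set by base equilibration to the equatorial ester.

Key step: step 13

**Remarks**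

- Numbering: ring A = C1–C5, C10; ring B = C5–C10; C17 = carboxyl on C8; C18 = CH3 and C19 = carboxyl on C4; C20 = CH3 on C10; chain C11, C12; lactone C13–C16.
- Assumption: the (S,S)‑bis(oxazoline) copper catalyst is taken to open the acrylimide face that gives (S) at the carbonyl‑bearing carbon, as with simple 1‑substituted dienes. The antipodal ligand is equally available.
- The sulfur‑bearing carbon C13 (compounds 16–29) and the phosphonate carbon C8 of 14 are stereo‑mixtures that are erased later, so their SMILES leave them open.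

**Step 1**
Reactants: 1 3‑[(tert‑butyldimethylsilyl)oxy]propanal; 2 2‑(triphenyl‑λ5‑phosphanylidene)propanal
Product: 3 (E)‑5‑[(tert‑butyldimethylsilyl)oxy]‑2‑methylpent‑2‑enal
Conditions: toluene, 80 °C
Reagents that add atoms: none
Why: Wittig olefination with a formyl‑stabilised ylide should give the (E)‑trisubstituted enal, the geometry that later places the side chain on the outside of the diene.

**Step 2**
Reactants: 3 (E)‑enal
Product: 4 (E)‑tert‑butyl(dimethyl)[(4‑methylhexa‑3,5‑dien‑1‑yl)oxy]silane
Conditions: Ph3PCH3Br, t‑BuOK, THF, 0 °C → rt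
Reagents that add atoms: methylenetriphenylphosphorane (from methyltriphenylphosphonium bromide), C=P(c1ccccc1)(c1ccccc1)c1ccccc1
Why: Wittig methylenation with a non‑stabilised ylide turns CHO into the vinyl group without touching the (E)‑alkene or the silyl ether.

**Step 3**
Reactants: 4 diene; 5 3‑acryloyl‑1,3‑oxazolidin‑2‑one
Product: 6 3‑{[(1S,2S)‑2‑{2‑[(tert‑butyldimethylsilyl)oxy]ethyl}‑3‑methylcyclohex‑3‑en‑1‑yl]carbonyl}‑1,3‑oxazolidin‑2‑one (cis adduct)
Conditions: [Cu((S,S)‑t‑Bu‑box)](SbF6)2 (10 mol %; t‑Bu‑box = 2,2'‑(propane‑2,2‑diyl)bis(4‑tert‑butyl‑4,5‑dihydrooxazole)), CH2Cl2, rt; trans adduct removed by chromatography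
Reagents that add atoms: none
Why: In this catalytic asymmetric Diels–Alder reaction the s‑cis acrylimide chelated to square‑planar divalent copper is open on one face only, the 1‑alkyl terminus of the diene directs "ortho" bonding (C4–C5) and the endo mode gives the cis adduct, so C5 is set (5α‑H), and the trans (exo) adduct must be removed here because after step 5 it would feed the enantiomeric series.

**Step 4**
Reactants: 6 cis imide
Product: 7 4‑methoxybenzyl (1S,2S)‑2‑{2‑[(tert‑butyldimethylsilyl)oxy]ethyl}‑3‑methylcyclohex‑3‑ene‑1‑carboxylate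
Conditions: 4‑MeOC6H4CH2OH, n‑BuLi, THF, 0 °C; NH4Cl quench
Reagents that add atoms: 4‑methoxybenzyl alcohol, COc1ccc(CO)cc1
Why: Transesterification of an N‑acyl oxazolidinone with a lithium benzylic alkoxide attacks the exocyclic carbonyl and installs the acid‑labile C19 ester, and any epimerisation at C4 is harmless because C4 is planarised in step 5.

**Step 5**
Reactants: 7 ester
Product: 9 4‑methoxybenzyl (1S,2R)‑2‑{2‑[(tert‑butyldimethylsilyl)oxy]ethyl}‑1,3‑dimethylcyclohex‑3‑ene‑1‑carboxylate (CH3 trans, ester cis to the side chain), via lithium ester enolate 8 (not isolated)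
Conditions: LDA, THF, −78 °C; MeI, DMPU, −78 → −20 °C
Reagents that add atoms: iodomethane, CI
Why: In this alkylation of an exocyclic ester enolate, allylic strain from the enolate oxygens and from the C10 methyl holds the C5 chain pseudoaxial, so MeI should add to C4 on the opposite face and set the quaternary centre with C18 trans and C19 cis to the chain.

**Step 6**
Reactants: 9 silyl ether
Product: 10 4‑methoxybenzyl (1S,2R)‑2‑(2‑hydroxyethyl)‑1,3‑dimethylcyclohex‑3‑ene‑1‑carboxylate
Conditions: camphorsulfonic acid (cat.), MeOH, 0 °C → rt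
Reagents that add atoms: none
Why: Acid‑catalysed methanolysis of a primary silyl ether is mild enough for the hindered 4‑methoxybenzyl ester and the trisubstituted alkene.

**Step 7**
Reactants: 10 alcohol
Product: 11 4‑methoxybenzyl (1S,2R)‑2‑(2‑iodoethyl)‑1,3‑dimethylcyclohex‑3‑ene‑1‑carboxylate
Conditions: I2, PPh3, imidazole, CH2Cl2, 0 °C
Reagents that add atoms: iodine, II
Why: Appel‑type iodination proceeds by SN2 attack on the alkoxyphosphonium ion of the unhindered primary alcohol at C7.

**Step 8**
Reactants: 11 iodide; 12 ethyl 2‑(diphenoxyphosphoryl)acetate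
Product: 14 ethyl 2‑(diphenoxyphosphoryl)‑4‑[(1R,6S)‑6‑{[(4‑methoxybenzyl)oxy]carbonyl}‑2,6‑dimethylcyclohex‑2‑en‑1‑yl]butanoate, via sodium phosphonoacetate 13 (not isolated)
Conditions: NaH, DMSO, rt; then 11, rt → 50 °C
Reagents that add atoms: none
Why: C‑alkylation of a phosphonoacetate salt with a primary iodide is the standard entry to α‑substituted diaryl phosphonoacetates and forms C7–C8.

**Step 9**
Reactants: 15 3‑bromooxolan‑2‑one (α‑bromo‑γ‑butyrolactone)
Product: 16 3‑(phenylsulfanyl)oxolan‑2‑one
Conditions: PhSH, Et3N, CH2Cl2, 0 °C → rt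
Reagents that add atoms: thiophenol, Sc1ccccc1
Why: SN2 displacement of the activated α‑bromide gives the closed lactone ring whose sulfur acidifies C13 now and leaves later to create C13=C14.

**Step 10**
Reactants: 16 sulfanyl lactone; 17 2‑(2‑bromoethyl)‑1,3‑dioxolane
Product: 19 3‑[2‑(1,3‑dioxolan‑2‑yl)ethyl]‑3‑(phenylsulfanyl)oxolan‑2‑one, via lithium lactone enolate 18 (not isolated)
Conditions: LDA, THF–DMPU, −78 °C; then 17, −78 °C → rt
Reagents that add atoms: none
Why: Alkylation of the sulfur‑stabilised lactone enolate with a primary halide is the reaction type used for α‑alkyl butenolide precursors and forms C12–C13.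

**Step 11**
Reactants: 19 acetal
Product: 20 3‑[2‑oxo‑3‑(phenylsulfanyl)oxolan‑3‑yl]propanal
Conditions: 1 M HCl, THF, rt
Reagents that add atoms: water, O
Why: Acid hydrolysis of the dioxolane frees the C9 aldehyde while lactone and sulfide are inert to dilute acid.

**Step 12**
Reactants: 14 phosphonate; 20 aldehyde
Product: 22 ethyl (2Z)‑2‑{2‑[(1R,6S)‑6‑{[(4‑methoxybenzyl)oxy]carbonyl}‑2,6‑dimethylcyclohex‑2‑en‑1‑yl]ethyl}‑5‑[2‑oxo‑3‑(phenylsulfanyl)oxolan‑3‑yl]pent‑2‑enoate, via potassium phosphonate salt 21 (not isolated)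
Conditions: t‑BuOK, THF, −78 °C; then 20, −78 → 0 °C
Reagents that add atoms: none
Why: In this Horner–Wadsworth–Emmons olefination with a diaryl phosphonate the electron‑poor aryloxy groups make collapse of the first‑formed adduct fast, so the (Z)‑trisubstituted enoate (C11 cis to CO2Et, trans to C7) should form under kinetic control.

**Step 13**
Reactants: 22 Z‑enoate
Product: 25 19‑(4‑methoxybenzyl) 17‑ethyl diester of the 13‑(phenylsulfanyl)‑13,14‑dihydro target as its C8 epimer (trans‑decalin, 5α‑H, 9α‑H, 10β‑CH3, 8α‑H, axial 8β‑CO2Et), via C10 tertiary radical 23 (not isolated), via C8 ester radical 24 (not isolated)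
Conditions: Fe(acac)3 (30 mol %), PhSiH3 (3 equiv), EtOH (0.01 M), 60 °C
Reagents that add atoms: none
Why: An iron hydride formed from Fe(acac)3 and PhSiH3 transfers H· to C1 of the C1=C10 alkene to give the nucleophilic tertiary radical 23, which adds to C9, the β carbon of the enoate, and the ester‑stabilised radical 24 is reduced by divalent iron to the enolate and protonated by ethanol. The closest known reaction type is the iron‑catalysed reductive olefin coupling (hydrogen‑atom‑transfer‑initiated Giese reaction) in its intramolecular form, with the stereochemical course of the ring B closure of radical polyene cyclisations. Ring B closes 6‑endo‑trig, because 5‑exo attack at C8 is contra‑polar and would join two fully substituted carbons. For C10, ring A reacts as the chair with equatorial C5 chain and axial C19 ester, which screens the β face, so C9 bonds from the α face, C20 becomes axial and the fusion trans; for C9, in the chair‑like transition state the enoate substituent trans to C7 (C11 of the Z‑isomer) becomes equatorial (9α‑H); for C8, protonation from the open α face, away from axial C20, is expected to leave the ester axial, which step 14 corrects. The step needs H· transfer to the ring alkene only, which is secured because the sole other alkene is the electron‑poor enoate and C13=C14 is masked as the saturated sulfanyl lactone, while high dilution suppresses intermolecular addition.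

**Step 14**
Reactants: 25 diester
Product: 28 19‑(4‑methoxybenzyl) ester 17‑acid of the 13‑(phenylsulfanyl)‑13,14‑dihydro target (8β‑H, equatorial 8α‑CO2H), via equatorial C17 ethyl ester 26 (not isolated), via seco hydroxy diacid 27 (not isolated)
Conditions: NaOEt, EtOH, reflux; then H2O, reflux; then 1 M HCl, rt
Reagents that add atoms: water, O
Why: Base equilibration through the ester enolate relieves the 1,3‑diaxial clash of the C17 ester with C20 and sets C8 as the equatorial epimer, which is then saponified, while the neopentyl axial C19 ester resists attack and the lactone opened by hydroxide closes again on acidification.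

**Step 15**
Reactants: 28 sulfide acid
Product: 30 19‑(4‑methoxybenzyl) ester of the target (13‑en‑16,15‑olide, free 17‑acid), via sulfoxide 29 (not isolated)
Conditions: mCPBA (1.0 equiv), CH2Cl2, −78 → 0 °C; then toluene, 110 °C
Reagents that add atoms: 3‑chloroperbenzoic acid, O=C(OO)c1cccc(Cl)c1 (its oxygen is carried by 29 only)
Why: Sulfide oxidation followed by thermal syn elimination of the sulfoxide is the standard unmasking of α‑alkyl butenolides, takes a ring hydrogen at C14 to give the conjugated endocyclic C13=C14 bond, and erases the C13 centre.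

**Step 16**
Reactants: 30 mono ester
Product: 31 target, labd‑13‑en‑16,15‑olide‑17,19‑dioic acid (4S,5α‑H,8β‑H,9α‑H,10β‑CH3)
Conditions: CF3CO2H, anisole, CH2Cl2, 0 °C → rt
Reagents that add atoms: none
Why: Acidolysis of the 4‑methoxybenzyl ester runs by an SN1 path at the benzylic carbon, so it is independent of the crowding at C19 and leaves the butenolide and all stereocentres untouched.

**Compound list**

1 | 3‑[(tert‑butyldimethylsilyl)oxy]propanal | O=CCCO[Si](C)(C)C(C)(C)C | starting material
2 | 2‑(triphenyl‑λ5‑phosphanylidene)propanal | CC(C=O)=P(c1ccccc1)(c1ccccc1)c1ccccc1 | starting material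
3 | (E)‑5‑[(tert‑butyldimethylsilyl)oxy]‑2‑methylpent‑2‑enal | O=C/C(C)=C/CCO[Si](C)(C)C(C)(C)C | intermediate
4 | (E)‑tert‑butyl(dimethyl)[(4‑methylhexa‑3,5‑dien‑1‑yl)oxy]silane | C=C/C(C)=C/CCO[Si](C)(C)C(C)(C)C | intermediate
5 | 3‑acryloyl‑1,3‑oxazolidin‑2‑one | C=CC(=O)N1CCOC1=O | starting material
6 | cis Diels–Alder imide | CC1=CCC[C@H](C(=O)N2CCOC2=O)[C@@H]1CCO[Si](C)(C)C(C)(C)C | intermediate
7 | 4‑methoxybenzyl ester (C4–H) | CC1=CCC[C@H](C(=O)OCc2ccc(OC)cc2)[C@@H]1CCO[Si](C)(C)C(C)(C)C | intermediate
8 | lithium ester enolate | CC1=CCCC(=C([O-])OCc2ccc(OC)cc2)[C@@H]1CCO[Si](C)(C)C(C)(C)C.[Li+] | intermediate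
9 | C4‑methylated ester, silyl ether | CC1=CCC[C@](C)(C(=O)OCc2ccc(OC)cc2)[C@@H]1CCO[Si](C)(C)C(C)(C)C | intermediate
10 | ring A alcohol | CC1=CCC[C@](C)(C(=O)OCc2ccc(OC)cc2)[C@@H]1CCO | intermediate
11 | ring A iodide | CC1=CCC[C@](C)(C(=O)OCc2ccc(OC)cc2)[C@@H]1CCI | intermediate
12 | ethyl 2‑(diphenoxyphosphoryl)acetate | CCOC(=O)CP(=O)(Oc1ccccc1)Oc1ccccc1 | starting material
13 | sodium salt of 12 | CCOC(=O)[CH-]P(=O)(Oc1ccccc1)Oc1ccccc1.[Na+] | intermediate
14 | ring A phosphonate | CC1=CCC[C@](C)(C(=O)OCc2ccc(OC)cc2)[C@@H]1CCC(C(=O)OCC)P(=O)(Oc2ccccc2)Oc2ccccc2 | intermediate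
15 | 3‑bromooxolan‑2‑one | O=C1OCCC1Br | starting material
16 | 3‑(phenylsulfanyl)oxolan‑2‑one | O=C1OCCC1Sc1ccccc1 | intermediate
17 | 2‑(2‑bromoethyl)‑1,3‑dioxolane | BrCCC1OCCO1 | starting material
18 | lithium enolate of 16 | [Li+].[O-]C1=C(Sc2ccccc2)CCO1 | intermediate
19 | alkylated lactone acetal | O=C1OCCC1(CCC2OCCO2)Sc2ccccc2 | intermediate
20 | lactone aldehyde | O=CCCC1(Sc2ccccc2)CCOC1=O | intermediate
21 | potassium salt of 14 | CC1=CCC[C@](C)(C(=O)OCc2ccc(OC)cc2)[C@@H]1CC[C-](C(=O)OCC)P(=O)(Oc2ccccc2)Oc2ccccc2.[K+] | intermediate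
22 | Z‑enoate (cyclisation substrate) | CC1=CCC[C@](C)(C(=O)OCc2ccc(OC)cc2)[C@@H]1CC/C(C(=O)OCC)=C/CCC2(Sc3ccccc3)CCOC2=O | intermediate
23 | C10 tertiary radical | C[C]1CCC[C@](C)(C(=O)OCc2ccc(OC)cc2)[C@@H]1CC/C(C(=O)OCC)=C/CCC2(Sc3ccccc3)CCOC2=O | intermediate
24 | C8 ester radical (ring B closed) | C[C@]12CCC[C@](C)(C(=O)OCc3ccc(OC)cc3)[C@@H]1CC[C](C(=O)OCC)[C@@H]2CCC4(Sc5ccccc5)CCOC4=O | intermediate
25 | trans‑decalin diester, axial C17 ester | C[C@]12CCC[C@](C)(C(=O)OCc3ccc(OC)cc3)[C@@H]1CC[C@H](C(=O)OCC)[C@@H]2CCC4(Sc5ccccc5)CCOC4=O | intermediate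
26 | trans‑decalin diester, equatorial C17 ester | C[C@]12CCC[C@](C)(C(=O)OCc3ccc(OC)cc3)[C@@H]1CC[C@@H](C(=O)OCC)[C@@H]2CCC4(Sc5ccccc5)CCOC4=O | intermediate
27 | seco hydroxy diacid | C[C@]12CCC[C@](C)(C(=O)OCc3ccc(OC)cc3)[C@@H]1CC[C@@H](C(=O)O)[C@@H]2CCC(CCO)(Sc4ccccc4)C(=O)O | intermediate
28 | 17‑acid, sulfanyl lactone | C[C@]12CCC[C@](C)(C(=O)OCc3ccc(OC)cc3)[C@@H]1CC[C@@H](C(=O)O)[C@@H]2CCC4(Sc5ccccc5)CCOC4=O | intermediate
29 | sulfoxide | C[C@]12CCC[C@](C)(C(=O)OCc3ccc(OC)cc3)[C@@H]1CC[C@@H](C(=O)O)[C@@H]2CCC4(S(=O)c5ccccc5)CCOC4=O | intermediate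
30 | butenolide 19‑(4‑methoxybenzyl) ester | C[C@]12CCC[C@](C)(C(=O)OCc3ccc(OC)cc3)[C@@H]1CC[C@@H](C(=O)O)[C@@H]2CCC4=CCOC4=O | intermediate
31 | target | C[C@]12CCC[C@](C)(C(=O)O)[C@@H]1CC[C@@H](C(=O)O)[C@@H]2CCC1=CCOC1=O | target

**Step count**

Total step count: 16. Longest linear sequence: 13 (steps 1–8 and 12–16).

**Steps most likely to fail**

**Step 13.** The C10 radical may be quenched by the hydrogen‑atom donors in the flask, giving net hydrogenation of C1=C10, faster than the 6‑endo closure. The fallback sets out from 22 and comes back at 25, and it makes the same radical with no hydrogen‑atom donor present.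
- Mukaiyama hydration of 22 (Mn(dpm)3, PhSiH3, O2, i‑PrOH, 0 °C), in which O2 traps the radical before it can cyclise, should give the tertiary C10 alcohol F1.
- Acylation with methyl chlorooxoacetate (Et3N, DMAP, CH2Cl2) gives the mixed methyl oxalate F2.
- One equivalent of aqueous CsOH in THF cleaves only the activated oxalate methyl ester to the cesium oxalate F3.
- Blue‑light irradiation with [Ir(dF(CF3)ppy)2(dtbbpy)]PF6 (DME–DMF, H2O, 60 °C) oxidises the oxalate, and CO2 is lost twice.
- The C10 radical then closes ring B, and the C8 radical is reduced by the reduced photocatalyst and protonated by water to give 25.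

**Step 12.** Kinetic control may be lost with the bulky α‑substituent, so that adduct equilibration gives the E‑enoate, which would lead to the C9 epimer in step 13. The fallback sets out from 11 and 20 and comes back at 22, and it fixes the geometry by syn hydrometalation and stereoretentive cross‑coupling.
- Ohira–Bestmann homologation of 20 (dimethyl (1‑diazo‑2‑oxopropyl)phosphonate, K2CO3, MeOH) gives the terminal alkyne F4.
- Carboxylation and esterification (AgI cat., Cs2CO3, CO2, DMF, then EtI) gives the ynoate F5.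
- Syn hydrostannation catalysed by zerovalent palladium (Pd(PPh3)4, Bu3SnH, THF) places tin on the α carbon and gives the (E)‑α‑stannyl enoate F6.
- Iododestannylation (I2, CH2Cl2) proceeds with retention to the (E)‑α‑iodo enoate F7.
- Zinc insertion into 11 (Zn, LiCl, THF) gives the alkylzinc iodide F8.
- Negishi coupling of F8 with F7 (PdCl2(dppf), THF) forms C7–C8 with retention and delivers 22.

**Step 3.** Endo/exo and facial selectivity may be poor when the 1,2‑disubstituted diene meets the copper catalyst. The fallback sets out from 4 and comes back at 7, and it uses a covalently bound auxiliary and a stronger chelating Lewis acid.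
- (R)‑4‑Benzyl‑1,3‑oxazolidin‑2‑one is acylated (n‑BuLi, acryloyl chloride, THF, −78 °C) to the chiral acrylimide F9.
- Its Diels–Alder reaction with 4 (Et2AlCl, CH2Cl2, −78 °C) takes place on the face opposite to the benzyl group and in the endo mode, giving the auxiliary‑bearing cis adduct F10, which is purified as a single diastereomer.
- Lithium 4‑methoxybenzyl oxide, as in step 4, then gives 7.

**Further compounds**

F1 | step 13 | tertiary C10 alcohol of 22 | CC1(O)CCC[C@](C)(C(=O)OCc2ccc(OC)cc2)[C@@H]1CC/C(C(=O)OCC)=C/CCC2(Sc3ccccc3)CCOC2=O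
F2 | step 13 | C10 methyl oxalate | COC(=O)C(=O)OC1(C)CCC[C@](C)(C(=O)OCc2ccc(OC)cc2)[C@@H]1CC/C(C(=O)OCC)=C/CCC2(Sc3ccccc3)CCOC2=O
F3 | step 13 | C10 cesium oxalate | [Cs+].[O-]C(=O)C(=O)OC1(C)CCC[C@](C)(C(=O)OCc2ccc(OC)cc2)[C@@H]1CC/C(C(=O)OCC)=C/CCC2(Sc3ccccc3)CCOC2=O
F4 | step 12 | 3‑(but‑3‑yn‑1‑yl)‑3‑(phenylsulfanyl)oxolan‑2‑one | C#CCCC1(Sc2ccccc2)CCOC1=O
F5 | step 12 | ethyl 5‑[2‑oxo‑3‑(phenylsulfanyl)oxolan‑3‑yl]pent‑2‑ynoate | CCOC(=O)C#CCCC1(Sc2ccccc2)CCOC1=O
F6 | step 12 | ethyl (E)‑2‑(tributylstannyl)pent‑2‑enoate derivative | CCCC[Sn](CCCC)(CCCC)/C(C(=O)OCC)=C/CCC1(Sc2ccccc2)CCOC1=O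
F7 | step 12 | ethyl (E)‑2‑iodopent‑2‑enoate derivative | I/C(C(=O)OCC)=C/CCC1(Sc2ccccc2)CCOC1=O
F8 | step 12 | ring A alkylzinc iodide | CC1=CCC[C@](C)(C(=O)OCc2ccc(OC)cc2)[C@@H]1CC[Zn]I
F9 | step 3 | (R)‑3‑acryloyl‑4‑benzyl‑1,3‑oxazolidin‑2‑one | C=CC(=O)N1[C@H](Cc2ccccc2)COC1=O
F10 | step 3 | auxiliary‑bearing cis adduct | CC1=CCC[C@H](C(=O)N2[C@H](Cc3ccccc3)COC2=O)[C@@H]1CCO[Si](C)(C)C(C)(C)C
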